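The data are simulated for substances that don't exist; scatter was added.

The violet run, 0.22 mM of J against 0.80 mM of X, levels off at a mean reading of 78.7% Z, and the rest of the J is taken here to have gone elsewhere. From this reading, the branch ratio S in violet is 3.69: the J ending in Z over the J ending elsewhere, a selectivity factor. It replaces a changing competition along the violet run by its mean.

| flask | J | X | remark | time |
|---|---|---|---|---|
| violet | 0.22 mM | 0.80 mM | run made earlier |  |
| ochre | 0.64 mM | 0.80 mM | run made earlier |  |
| amber | 1.9 mM | 0.80 mM | run made earlier |  |
| larch | 0.25 mM | 0.800 mM |  | 3.0 min |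
| oak | 0.50 mM | 0.800 mM |  | 3.0 min |
| cedar | 1.0 mM | 0.800 mM |  | 3.0 min |
| maple | 2.0 mM | 0.800 mM |  | 3.0 min |

| violet: time / s | violet: Z / % | ochre: time / s | ochre: Z / % | amber: time / s | amber: Z / % |
|---|---|---|---|---|---|
| 10.0 | 48 | 10.0 | 35 | 10.0 | 17 |
| 25.0 | 69 | 25.0 | 51 | 15.0 | 16 |
| 40.0 | 78 | 40.0 | 57 | 25.0 | 16 |
| 60.0 | 78 | 60.0 | 58 | 50.0 | 13 |
| 90.0 | 80 | 90.0 | 63 | 90.0 | 17 |

(scatter of a reading: 2 percentage points)

- "hardly changes" means that all values lie within two and a half points (for a concentration: within two and a half percent of the largest)
- a step back or a flat step of under half a percent of the largest counts as no turn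

* [Z] at the end for larch, oak, cedar, maple, in this order
* how that number moves from the first to the last of them (falls, then rises / falls all the way / rises all the way / rises, then falls / hardly changes)

Two extreme flasks can be solved in the head. If X stays near its charge, S keeps its violet value of 3.69 whatever J is charged, and Z is the violet share of J: 0.197 mM for larch, but 1.57 mM for maple. In the other extreme Z stops at a ceiling that more J does not raise, as the amber readings do, level from 10.0 s on at a mean of 0.300 mM, under that maple figure.

The ochre run lies between them: its plateau reads 0.380 mM of Z, and its ratio 1.46 is lower than violet's. The reckoning here therefore puts larch at the first extreme, maple at the second, and oak and cedar near ochre's 0.380 mM, so the row climbs and comes down.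

The forecast gives 0.175 mM, 0.27 mM, 0.32 mM and 0.24 mM, and says rises, then falls, on the ground that “The plateaus show that X dies before J is used up, even with X in excess”. It shares that shape but stands lower than the reckoning here at both ends, for larch and for maple.

The flasks give 0.194 mM, 0.343 mM, 0.370 mM and 0.303 mM: rises, then falls, turning at 0.72 mM of J.

    J + X → G (k = 130 M⁻¹ s⁻¹)
    J ⇌ D (K = 2.70, k = 0.0250 s⁻¹)
    X + G → Z (k = 860 M⁻¹ s⁻¹)
    D → E (k = 0.0920 s⁻¹)
    E ⇌ Q (K = 1.70, k = 0.0280 s⁻¹)

In larch, J enters the step with X at 4.2 times its forward rate into D at the start and 3.3 times at 0.0958 min, and the flask ends with 51.6% of its X left and S at 3.43, under the violet reading of 3.69. In maple, X stands at 0% of its charge by 1.50 min with J still at 9.74% of the J charged, and S ends at 0.178, far below the violet reading.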